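Target left standing in the flasks below does not stay target, and the set-ups differ in how long it stands.

the same everywhere: starting material 0.40 M
- blue: partner 0.40 M; protic impurity 0.040 M; run made earlier
- teal: partner 0.20 M; protic impurity 0.040 M; run made earlier
- ochre: partner 0.80 M; protic impurity 0.040 M; run made earlier
- Tuesday's: partner 0.400 M; protic impurity 0.0400 M; a closed flask charged with all of it at once and left for 2.0 h; time 2.0 h
- Saturday's: partner 0.400 M (fed, over 1.60 h); protic impurity 0.0400 M; all but partner at the start; partner goes in evenly over 1.60 h, the run ends at 2.0 h; time 2.0 h
- Monday's: partner 0.400 M; protic impurity 0.0400 M; a tube with plug flow, the mixed feed as stated, residence time 2.0 h; time 2.0 h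
- Friday's: partner 0.400 M; protic impurity 0.0400 M; a single well-mixed tank run continuously and read at steady state, 2.0 h in it on average

blue run (percent of the starting material charged)

| time / min | target / % | isomer of the product / % |
|---|---|---|
| 6.00 | 0 | 0 |
| 8.00 | 2 | 0 |
| 12.0 | 2 | 0 |
| 20.0 | 3 | 0 |
| 30.0 | 6 | 2 |
| 50.0 | 17 | 1 |
| 80.0 | 25 | 6 |

teal run (percent of the starting material charged)

| time / h | target / % | isomer of the product / % |
|---|---|---|
| 0.333 | 2 | 0 |
| 0.667 | 5 | 0 |
| 1.00 | 13 | 2 |
| 1.33 | 14 | 3 |
| 1.50 | 18 | 6 |
| 2.00 | 19 | 6 |
| 2.50 | 17 | 8 |

ochre run (percent of the starting material charged)

| time / h | target / % | isomer of the product / % |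
|---|---|---|
| 0.200 | 0 | 0 |
| 0.333 | 7 | 1 |
| 0.417 | 8 | 0 |
| 0.667 | 22 | 1 |
| 1.00 | 34 | 8 |
| 1.50 | 44 | 16 |
| 2.50 | 44 | 27 |

(scatter of a reading: 1.5 percentage points)

- the stated concentrations are those of everything mixed, before any reaction; amounts are the same in each set-up
- the feed brings no volume worth counting
- the earlier runs were made in a closed, stirred flask

* the set-up with the highest share of target in all that became target or isomer of the product, at the outlet or at the end ("none" if the first two lie within 2 percentage points) (Tuesday's / Saturday's / Monday's / Friday's / none)
* share of target in all that became target or isomer of the product, at the outlet or at the end, Tuesday's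
* share of target in all that became target or isomer of the product, at the outlet or at the end, Saturday's
* share of target in all that became target or isomer of the product, at the outlet or at the end, Monday's
* share of target in all that became target or isomer of the product, at the outlet or at the end, Friday's

The ochre run shows the loss. From 1.00 h to 2.50 h its isomer of the product climbs from 8% to 27%, while target reads between 34% and 44%. Summing target over time from reading to reading, the isomer gained per unit of target standing one hour reads 0.299 h⁻¹, with the scatter of those readings. This is the ageing constant, taken as a first-order constant. The share asked for, a selectivity, then becomes a matter of age: by hand, isomer over target is taken as the constant times the mean time target has stood, and the share as one over one plus that product.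

Friday's tank holds its contents 2.0 h on average, so the share there comes to 62.6%. Monday's tube gives each portion the history of Tuesday's closed flask, and Tuesday's flask is the blue run continued. The last blue reading, 6% isomer on 25% target, means an age of 0.802 h. Target made at a steady pace gets older by half of the time passed, so the age reaches 1.14 h and the share for Tuesday's and Monday's is 74.6%.

For Saturday's feed this reckoning borrows teal, with half the partner and target still at 5% after 0.667 h. Taking that as the start, the age at the end is 0.666 h and the share 83.4%, so this reckoning puts Saturday's higher than Tuesday's, and Tuesday's higher than Friday's.

The forecast, which differs from this reckoning in its numbers, names Saturday's, with 73% for Tuesday's, 87% for Saturday's, 73% for Monday's and 62% for Friday's, holding that “slow feed stretches the induction to about 1 h, so product forms late and ages little”.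

The flask gives 70.1% for Tuesday's, 78.4% for Saturday's, 70.1% for Monday's and 62.8% for Friday's, so Saturday's leads.

    partner → second intermediate (k = 0.0220 min⁻¹)
    starting material → open intermediate (k = 0.0299 min⁻¹)
    open intermediate + second intermediate → target (k = 0.0856 L mol⁻¹ min⁻¹)
    target ⇌ isomer of the product (K = 1.92, k = 0.00715 min⁻¹)
    partner + protic impurity → quenched reagent (k = 0.535 L mol⁻¹ min⁻¹)
    2 second intermediate → homo product (k = 0.0546 L mol⁻¹ min⁻¹)

At 2.00 h in Saturday's, the step from target to isomer runs 6.98 times as fast as its return, a net loss of 0.368 h⁻¹ per unit of target, above the ageing constant; over the stretch after the feed that constant gives 2.9 percentage points of isomer where Saturday's flask shows 3.6 points. Carried to Saturday's flask read at 5.0 h, starting from its isomer at 2.00 h and with its target at both times, the constant gives 33.8% isomer and a share of 47.3%, and that flask holds 34.7% isomer at a share of 46.6%.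

The runs were generated by integration from invented constants; the scatter is artificial.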